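**Assumptions:** 5,7-dihydroxychromone (CAS 31721-94-5) and (R)-t-BuPyOx are taken as commercially available. The (R)-ligand is chosen by extending the known sense of induction of (S)-t-BuPyOx on cyclic enones to chromone, which predicts (R)-flavanone from the (S)-ligand; this is my own facial mapping, not a recalled result, so confirm on the first batch by CD and switch ligand antipode if it is opposite.

## Retrosynthetic overview

1. The target (2S) comes from fluoride desilylation of its 5,7-bis-O-TBS ether; acid-labile protecting groups are avoided because the ArCH=CH–CMe2OH unit ionises easily.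
2. The C2–C1' bond and the only stereocentre come from a Pd(II)/(R)-t-BuPyOx asymmetric conjugate addition of the B-ring arylboronic acid to 5,7-bis(TBSO)chromone.
3. The boronic acid comes from 2-bromo-4-chloro-6-iodoanisole by three halogen-selective couplings: Heck at C–I, Stille prenylation at C–Br, Pd-borylation at C–Cl.
4. The trihaloanisole comes from 2-bromo-4-chlorophenol by ortho-iodination and O-methylation.
5. No ring is built: the B ring and the A/C chromone bicycle are bought preformed, and the pyranone ring is only saturated in the conjugate addition.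

## Route

**Step 1**
Reactants: 1, 2-bromo-4-chlorophenol; 2, N-iodosuccinimide
Product: 3, 2-bromo-4-chloro-6-iodophenol
Conditions: NIS (1.05 equiv), TsOH·H2O (10 mol%), MeCN, rt
Reagents that add atoms: N-iodosuccinimide, O=C1CCC(=O)N1I
Why: Electrophilic aromatic iodination goes to the only free position ortho to the OH, since the para position and the other ortho position are blocked.

**Step 2**
Reactants: 3; 4, iodomethane
Product: 5, 1-bromo-5-chloro-3-iodo-2-methoxybenzene (2-bromo-4-chloro-6-iodoanisole)
Conditions: MeI, K2CO3, acetone, 50 °C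
Reagents that add atoms: iodomethane, CI
Why: Williamson O-methylation of an acidic di-ortho-halophenol is reliable with the small electrophile MeI.

**Step 3**
Reactants: 5; 6, 2-methylbut-3-en-2-ol
Product: 7, (E)-4-(3-bromo-5-chloro-2-methoxyphenyl)-2-methylbut-3-en-2-ol
Conditions: 6 (1.5 equiv), Pd(OAc)2 (5 mol%), n-Bu4NCl, NaHCO3, DMF, 60 °C
Reagents that add atoms: 2-methylbut-3-en-2-ol, C=CC(C)(C)O
Why: A ligand-free Heck reaction (Jeffery conditions) inserts only into C–I at this temperature, leaving C–Br and C–Cl, and syn-insertion/syn-β-H elimination gives the E-alkene (the quaternary carbinol prevents isomerisation).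

**Step 4**
Reactants: 7; 8, tributyl(3-methylbut-2-en-1-yl)stannane
Product: 9, (E)-4-[5-chloro-2-methoxy-3-(3-methylbut-2-en-1-yl)phenyl]-2-methylbut-3-en-2-ol
Conditions: 8 (1.3 equiv), Pd(PPh3)4 (5 mol%), degassed DMF, 100 °C
Reagents that add atoms: tributyl(prenyl)stannane, CCCC[Sn](CCCC)(CCCC)CC=C(C)C
Why: Stille coupling under neutral conditions engages C–Br but not C–Cl with a PPh3 catalyst, gives mainly the linear (α) prenyl arene, and tolerates the free tertiary allylic alcohol.

**Step 5**
Reactants: 9; 10, tetrahydroxydiboron
Product: 11, {3-[(E)-3-hydroxy-3-methylbut-1-en-1-yl]-4-methoxy-5-(3-methylbut-2-en-1-yl)phenyl}boronic acid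
Conditions: B2(OH)4 (2 equiv), XPhos-Pd-G2 (2 mol%), XPhos (4 mol%), KOAc, EtOH, 80 °C; neutral aqueous work-up, used crude
Reagents that add atoms: tetrahydroxydiboron, OB(O)B(O)O
Why: Miyaura-type borylation of the unhindered aryl chloride with an XPhos catalyst gives the free boronic acid directly under weakly basic conditions that do not affect either alkene or the carbinol.

**Step 6**
Reactants: 12, 5,7-dihydroxy-4H-chromen-4-one; 13, tert-butyldimethylsilyl triflate
Product: 14, 5,7-bis[(tert-butyldimethylsilyl)oxy]-4H-chromen-4-one
Conditions: TBSOTf (2.5 equiv), 2,6-lutidine, CH2Cl2, 0 °C to rt; NaHCO3 work-up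
Reagents that add atoms: TBSOTf, CC(C)(C)[Si](C)(C)OS(=O)(=O)C(F)(F)F
Why: Silyl triflate O-silylation caps both phenols, including the chelated 5-OH, with groups that can later be removed by fluoride without acid.

**Step 7**
Reactants: 14; 11 (1.5 equiv)
Product: 15, (2S)-5,7-bis[(tert-butyldimethylsilyl)oxy]-2-{3-[(E)-3-hydroxy-3-methylbut-1-en-1-yl]-4-methoxy-5-(3-methylbut-2-en-1-yl)phenyl}chroman-4-one
Conditions: Pd(OCOCF3)2 (5 mol%), (R)-t-BuPyOx (6 mol%), NH4PF6 (30 mol%), H2O (5 equiv), ClCH2CH2Cl, 60 °C
Reagents that add atoms: none beyond reactants 11 and 14 (water supplies only the C3 hydrogen)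
Why: In this Pd(II)/pyridine-oxazoline asymmetric conjugate addition, the cationic aryl–Pd(PyOx) species carbopalladates the chromone C2=C3 bond on the enantioface left open by the ligand t-Bu group and the Pd enolate is protonated, so the (R)-ligand is expected to set C2 as S (see assumption); no Pd(0) or syn β-H is available, so no flavone or Heck by-products form.

**Step 8**
Reactants: 15
Product: 16, (2S)-5,7-dihydroxy-2-{3-[(E)-3-hydroxy-3-methylbut-1-en-1-yl]-4-methoxy-5-(3-methylbut-2-en-1-yl)phenyl}chroman-4-one (target)
Conditions: TBAF/AcOH (1:1, 2.5 equiv), THF, 0 °C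
Reagents that add atoms: none
Why: Buffered fluoride desilylation cleaves both aryl silyl ethers without acid (which would ionise the allylic carbinol) or free base (which would open the flavanone and racemise C2); any partly desilylated material from step 7 converges here.

## Compound list

1 | 2-bromo-4-chlorophenol | Oc1ccc(Cl)cc1Br | starting material
2 | N-iodosuccinimide | O=C1CCC(=O)N1I | starting material (reagent)
3 | 2-bromo-4-chloro-6-iodophenol | Oc1c(Br)cc(Cl)cc1I | intermediate
4 | iodomethane | CI | starting material (reagent)
5 | 1-bromo-5-chloro-3-iodo-2-methoxybenzene | COc1c(Br)cc(Cl)cc1I | intermediate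
6 | 2-methylbut-3-en-2-ol | C=CC(C)(C)O | starting material
7 | (E)-4-(3-bromo-5-chloro-2-methoxyphenyl)-2-methylbut-3-en-2-ol | COc1c(Br)cc(Cl)cc1/C=C/C(C)(C)O | intermediate
8 | tributyl(3-methylbut-2-en-1-yl)stannane | CCCC[Sn](CCCC)(CCCC)CC=C(C)C | starting material
9 | (E)-4-[5-chloro-2-methoxy-3-(3-methylbut-2-en-1-yl)phenyl]-2-methylbut-3-en-2-ol | COc1c(CC=C(C)C)cc(Cl)cc1/C=C/C(C)(C)O | intermediate
10 | tetrahydroxydiboron | OB(O)B(O)O | starting material (reagent)
11 | {3-[(E)-3-hydroxy-3-methylbut-1-en-1-yl]-4-methoxy-5-(3-methylbut-2-en-1-yl)phenyl}boronic acid | COc1c(CC=C(C)C)cc(B(O)O)cc1/C=C/C(C)(C)O | intermediate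
12 | 5,7-dihydroxy-4H-chromen-4-one | O=c1ccoc2cc(O)cc(O)c12 | starting material
13 | tert-butyldimethylsilyl trifluoromethanesulfonate | CC(C)(C)[Si](C)(C)OS(=O)(=O)C(F)(F)F | starting material (reagent)
14 | 5,7-bis[(tert-butyldimethylsilyl)oxy]-4H-chromen-4-one | O=c1ccoc2cc(O[Si](C)(C)C(C)(C)C)cc(O[Si](C)(C)C(C)(C)C)c12 | intermediate
15 | (2S)-5,7-bis(TBSO)-2-{3-[(E)-3-hydroxy-3-methylbut-1-enyl]-4-methoxy-5-prenylphenyl}chroman-4-one | COc1c(/C=C/C(C)(C)O)cc([C@@H]2CC(=O)c3c(O[Si](C)(C)C(C)(C)C)cc(O[Si](C)(C)C(C)(C)C)cc3O2)cc1CC=C(C)C | intermediate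
16 | (2S)-5,7-dihydroxy-2-{3-[(E)-3-hydroxy-3-methylbut-1-enyl]-4-methoxy-5-prenylphenyl}chroman-4-one | COc1c(/C=C/C(C)(C)O)cc([C@@H]2CC(=O)c3c(O)cc(O)cc3O2)cc1CC=C(C)C | target

## Summary

Total steps: 8. Longest linear sequence: 7 (steps 1, 2, 3, 4, 5, 7, 8); step 6 is a one-step side branch.

Steps most likely to fail, each with a fallback that changes the approach:

1. **Step 7 (asymmetric conjugate addition).** Risks are an electron-rich 5-substituted chromone, protodeboronation of the electron-rich boronic acid, Lewis-acid stress on the allylic carbinol, and ee or sense of induction. Fallback: abandon the chromone/boronic acid disconnection for a chalcone route.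
   - Make the B-ring aldehyde by the same Heck/Stille sequence on 3-bromo-5-iodo-4-methoxybenzaldehyde.
   - Condense it (Claisen–Schmidt) with 2'-hydroxy-4',6'-bis(allyloxy)acetophenone and cyclise to the racemic flavanone.
   - Recover the 2S ketone by Ru-TsDPEN transfer-hydrogenation kinetic resolution, then remove the allyl groups with Pd(0)/morpholine.
2. **Step 5 (borylation of the aryl chloride).** Risks are hydrodechlorination, partial alkene reduction, and handling of the free boronic acid. Fallback: change the halogen map to 4-bromo-2,6-diiodoanisole (mono-Heck, Stille, then Br/Li exchange with n-BuLi and B(OiPr)3), which replaces Pd-borylation with lithiation–borylation at the cost of a statistical mono-Heck.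
3. **Step 4 (Stille prenylation).** Risks are linear versus reverse-prenyl (γ) coupling and a sluggish ortho-methoxy bromide. Fallback: Stille allylation with allyltributylstannane (no regiochemical ambiguity) followed by cross-metathesis with 2-methyl-2-butene (Grubbs II) to build the prenyl group.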